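**Retrosynthetic overview**
- The hydroxyquinone comes last, by Teuber (Fremy's salt) oxidation of a 2-alkyl-4-chloro-5-methylresorcinol after acid unmasking.
- The carbinol–alkenyl bond and the (S)-carbinol come from exo addition of an (E)-alkenyltrifluoroborate (made from orcinol) to a 2-oxabicyclo[3.3.1]nonyl oxocarbenium ion built from the ring keto aldehyde.
- The quaternary carbon and the alpha-methyl centre come from conjugate methylation anti to the bought C4 methyl, then enolate methylation anti to the axial allyl group.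
- The ring–side-chain C–C bond is made by an anionic oxy-Cope rearrangement of a 1-allylcyclohex-2-en-1-ol, followed by regeneration of the enone.
- Ring order: the cyclohexene is closed first by ring-closing metathesis of an (S)-citronellene-derived dienol, the oxabicycle is transient, and the bought arene becomes the quinone last.

Assumption: the target is taken exactly as drawn, i.e. (2E,4S) side chain and (1S,2R,6S)-1,2,6-trimethyl-3-oxocyclohexyl unit; (S)-beta-citronellene and orcinol are taken as commercial.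

**Route**

Step 1
Reactants: 1 (S)-beta-citronellene [(3S)-3,7-dimethylocta-1,6-diene]
Product: 2 (4S)-4-methylhex-5-enal
Conditions: O3 (1.0 equiv), CH2Cl2, pyridine (cat.), −78 °C; Me2S, −78 °C → rt
Reagents that add atoms: ozone, O=[O+][O-]
Why: Ozone adds by 1,3-dipolar cycloaddition fastest to the electron-rich trisubstituted alkene, so this chemoselective ozonolysis cleaves only that bond and leaves the vinyl group and the bought stereocentre untouched.

Step 2
Reactants: 2 (4S)-4-methylhex-5-enal
Product: 3 (6S)-6-methylocta-1,7-dien-3-ol (mixture of C3 epimers)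
Conditions: CH2=CHMgBr, THF, −78 → 0 °C; aq. NH4Cl
Reagents that add atoms: vinylmagnesium bromide, C=C[Mg]Br
Why: Grignard 1,2-addition to the aldehyde gives the allylic alcohol needed for ring closure, and its new carbinol centre is deliberately unselective because it is oxidised away in step 4.

Step 3
Reactants: 3 (6S)-6-methylocta-1,7-dien-3-ol (mixture of C3 epimers)
Product: 4 (4S)-4-methylcyclohex-2-en-1-ol (mixture of C1 epimers)
Conditions: second-generation Grubbs catalyst RuCl2(=CHPh)(PCy3)(SIMes) (2 mol %), CH2Cl2, 40 °C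
Reagents that add atoms: none
Why: Ring-closing olefin metathesis of the 1,7-diene closes the unstrained cyclohexene with loss of ethene and does not touch the methyl-bearing stereocentre.

Step 4
Reactants: 4 (4S)-4-methylcyclohex-2-en-1-ol (mixture of C1 epimers)
Product: 5 (4S)-4-methylcyclohex-2-en-1-one
Conditions: MnO2, CH2Cl2, rt
Reagents that add atoms: none
Why: MnO2 oxidation of the allylic alcohol converges both carbinol epimers to the enone under neutral conditions that do not enolise toward the gamma stereocentre.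

Step 5
Reactants: 5 (4S)-4-methylcyclohex-2-en-1-one
Product: 6 (4S)-4-methyl-1-(prop-2-en-1-yl)cyclohex-2-en-1-ol (mixture of C1 epimers)
Conditions: CH2=CHCH2MgBr, Et2O, −78 °C; aq. NH4Cl
Reagents that add atoms: allylmagnesium bromide, C=CC[Mg]Br
Why: Allyl Grignard reagents add 1,2 to enones, giving the 1,5-dien-3-ol array for the oxy-Cope step, and the carbinol configuration is irrelevant because C1 and C3 both end up sp2.

Step 6
Reactants: 6 (4S)-4-methyl-1-(prop-2-en-1-yl)cyclohex-2-en-1-ol (mixture of C1 epimers)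
Product: 9 (4S)-4-methyl-3-(prop-2-en-1-yl)cyclohex-2-en-1-one, via potassium enolate 7 (not isolated), via alpha-selenyl ketone 8 (not isolated)
Conditions: KH, 18-crown-6, THF, 0 °C → rt; PhSeBr, −78 °C; then H2O2, pyridine, CH2Cl2, 0 °C → rt
Reagents that add atoms: none
Why: The potassium alkoxide undergoes an anionic oxy-Cope [3,3]-sigmatropic rearrangement that forms the C3–allyl bond and a regiodefined enolate, which is selenenylated and turned into the enone by selenoxide syn-elimination, so only the untouched C4 stereocentre remains.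

Step 7
Reactants: 9 (4S)-4-methyl-3-(prop-2-en-1-yl)cyclohex-2-en-1-one
Product: 11 (2R,3S,4S)-2,3,4-trimethyl-3-(prop-2-en-1-yl)cyclohexan-1-one, via lithium enolate 10 (not isolated)
Conditions: Me2CuLi, Et2O, −20 °C; then MeI, DMPU, −78 → 0 °C; cold NH4Cl quench
Reagents that add atoms: lithium dimethylcuprate, [Li+].C[Cu-]C; iodomethane, CI
Why: Gilman conjugate addition delivers methyl to C3 anti to the C4 methyl (allyl therefore cis to it), and the enolate is then methylated at C2 anti to the axial allyl group (tandem conjugate addition–alkylation), setting the quaternary and alpha centres under kinetic control from the bought centre.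

Step 8
Reactants: 11 (2R,3S,4S)-2,3,4-trimethyl-3-(prop-2-en-1-yl)cyclohexan-1-one
Product: 13 (1R,5S,6S,9R)-1,3-dimethoxy-5,6,9-trimethyl-2-oxabicyclo[3.3.1]nonane (mixture of C3 anomers), via keto aldehyde 12 (not isolated)
Conditions: O3, CH2Cl2/MeOH, −78 °C; Me2S; then CSA (cat.), MeOH, 4 Å molecular sieves, rt
Reagents that add atoms: ozone, O=[O+][O-]; methanol, CO
Why: Ozonolysis of the terminal alkene gives the 1,5-keto aldehyde, and acid-catalysed acetalisation with the acetaldehyde arm axial ties both carbonyls into the bicyclic bis-acetal, which masks the epimerisable alpha centre and sets up the carbinol stereocontrol.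

Step 9
Reactants: 14 orcinol (5-methylbenzene-1,3-diol)
Product: 15 1,3-bis(methoxymethoxy)-5-methylbenzene
Conditions: NaH, MOMCl, DMF, 0 °C → rt
Reagents that add atoms: chloromethyl methyl ether, COCCl
Why: Williamson-type O-alkylation of the bis-phenoxide installs MOM ethers that protect the phenols and direct the next lithiation.

Step 10
Reactants: 15 1,3-bis(methoxymethoxy)-5-methylbenzene
Product: 17 2-(but-2-yn-1-yl)-1,3-bis(methoxymethoxy)-5-methylbenzene, via aryllithium 16 (not isolated)
Conditions: n-BuLi, THF, 0 °C; CuI (10 mol %), 1-bromobut-2-yne, −78 °C → rt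
Reagents that add atoms: 1-bromobut-2-yne, CC#CCBr
Why: Directed ortho-metalation occurs at C2 between the two MOM-oxy groups, and copper-catalysed SN2 alkylation with the propargylic bromide gives the 2-butynyl arene.

Step 11
Reactants: 17 2-(but-2-yn-1-yl)-1,3-bis(methoxymethoxy)-5-methylbenzene
Product: 18 2-(but-2-yn-1-yl)-4-chloro-1,3-bis(methoxymethoxy)-5-methylbenzene
Conditions: NCS (1.0 equiv), MeCN, rt
Reagents that add atoms: N-chlorosuccinimide, O=C1CCC(=O)N1Cl
Why: Electrophilic aromatic chlorination takes place at one of the two symmetry-equivalent activated positions, so a single regioisomer forms.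

Step 12
Reactants: 18 2-(but-2-yn-1-yl)-4-chloro-1,3-bis(methoxymethoxy)-5-methylbenzene
Product: 20 4-chloro-2-[(2E)-3-iodobut-2-en-1-yl]-1,3-bis(methoxymethoxy)-5-methylbenzene, via alkenylzirconocene chloride 19 (not isolated)
Conditions: Cp2Zr(H)Cl (2.5 equiv), THF, 50 °C; then I2, 0 °C
Reagents that add atoms: iodine, II
Why: Syn hydrozirconation with excess Schwartz reagent equilibrates zirconium to the less hindered methyl-bearing carbon, and iodinolysis with retention gives the (E)-vinyl iodide that fixes the trisubstituted olefin geometry.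

Step 13
Reactants: 20 4-chloro-2-[(2E)-3-iodobut-2-en-1-yl]-1,3-bis(methoxymethoxy)-5-methylbenzene
Product: 23 potassium {(2Z)-4-[3-chloro-2,6-bis(methoxymethoxy)-4-methylphenyl]but-2-en-2-yl}trifluoroborate (boron trans to the benzylic CH2), via alkenyllithium 21 (not isolated), via lithium trimethoxyborate 22 (not isolated)
Conditions: t-BuLi (2.1 equiv), Et2O, −78 °C; B(OMe)3, −78 °C → rt; aq. KHF2, MeOH
Reagents that add atoms: trimethyl borate, COB(OC)OC; potassium hydrogen difluoride, [K+].F[H-]F
Why: Iodine–lithium exchange, borylation and fluoride exchange convert the vinyl iodide with retention of geometry into a bench-stable alkenyltrifluoroborate nucleophile.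

Step 14
Reactants: 13 (1R,5S,6S,9R)-1,3-dimethoxy-5,6,9-trimethyl-2-oxabicyclo[3.3.1]nonane (mixture of C3 anomers); 23 potassium {(2Z)-4-[3-chloro-2,6-bis(methoxymethoxy)-4-methylphenyl]but-2-en-2-yl}trifluoroborate
Product: 24 (1R,3S,5S,6S,9R)-3-{(2E)-4-[3-chloro-2,6-bis(methoxymethoxy)-4-methylphenyl]but-2-en-2-yl}-1-methoxy-5,6,9-trimethyl-2-oxabicyclo[3.3.1]nonane
Conditions: BF3·OEt2 (2 equiv), MeCN, −30 → 0 °C
Reagents that add atoms: none
Why: BF3 ionises the non-bridgehead acetal to a 2-oxabicyclo[3.3.1]non-2-enium ion, and the alkenyltrifluoroborate attacks its open exo face with retention of olefin geometry (acetal–trifluoroborate coupling), placing the alkenyl group equatorial and so setting the (S)-carbinol from the ring stereocentres.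

Step 15
Reactants: 24 (1R,3S,5S,6S,9R)-3-{(2E)-4-[3-chloro-2,6-bis(methoxymethoxy)-4-methylphenyl]but-2-en-2-yl}-1-methoxy-5,6,9-trimethyl-2-oxabicyclo[3.3.1]nonane
Product: 25 (2R,3S,4S)-3-[(2S,3E)-5-(3-chloro-2,6-dihydroxy-4-methylphenyl)-2-hydroxy-3-methylpent-3-en-1-yl]-2,3,4-trimethylcyclohexan-1-one
Conditions: 2 M aq. HCl, THF/MeOH, rt
Reagents that add atoms: water, O
Why: Mild aqueous acid hydrolyses the bridging methyl ketal back to ketone plus secondary alcohol and cleaves both aryl MOM acetals without appreciable enolisation of the alpha-methyl ketone.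

Step 16
Reactants: 25 (2R,3S,4S)-3-[(2S,3E)-5-(3-chloro-2,6-dihydroxy-4-methylphenyl)-2-hydroxy-3-methylpent-3-en-1-yl]-2,3,4-trimethylcyclohexan-1-one
Product: 26 2-chloro-5-hydroxy-6-[(2E,4S)-4-hydroxy-3-methyl-5-[(1S,2R,6S)-1,2,6-trimethyl-3-oxocyclohexyl]pent-2-en-1-yl]-3-methylcyclohexa-2,5-diene-1,4-dione (target CNP0469571.4)
Conditions: (KSO3)2NO (2.5 equiv), KH2PO4 buffer, H2O/acetone, 0 °C → rt
Reagents that add atoms: potassium nitrosodisulfonate, [K+].[K+].[O]N(S(=O)(=O)[O-])S(=O)(=O)[O-]
Why: Teuber oxidation with Fremy's salt oxidises the resorcinol at its only free position, para to a phenol, to the 2-hydroxy-1,4-benzoquinone without touching the allylic alcohol, ketone or olefin.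

**Compound list**

1 | (S)-beta-citronellene, (3S)-3,7-dimethylocta-1,6-diene | C=C[C@@H](C)CCC=C(C)C | starting material
2 | (4S)-4-methylhex-5-enal | O=CCC[C@H](C)C=C | intermediate
3 | (6S)-6-methylocta-1,7-dien-3-ol (C3 epimers) | C=CC(O)CC[C@H](C)C=C | intermediate
4 | (4S)-4-methylcyclohex-2-en-1-ol (C1 epimers) | OC1C=C[C@@H](C)CC1 | intermediate
5 | (4S)-4-methylcyclohex-2-en-1-one | O=C1C=C[C@@H](C)CC1 | intermediate
6 | (4S)-4-methyl-1-(prop-2-en-1-yl)cyclohex-2-en-1-ol (C1 epimers) | C=CCC1(O)C=C[C@@H](C)CC1 | intermediate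
7 | potassium (4S)-4-methyl-3-(prop-2-en-1-yl)cyclohex-1-en-1-olate (C3 epimers) | [K+].[O-]C1=CC(CC=C)[C@@H](C)CC1 | intermediate
8 | (4S)-4-methyl-2-(phenylselanyl)-3-(prop-2-en-1-yl)cyclohexan-1-one (C2/C3 epimers) | O=C1CC[C@H](C)C(CC=C)C1[Se]c1ccccc1 | intermediate
9 | (4S)-4-methyl-3-(prop-2-en-1-yl)cyclohex-2-en-1-one | O=C1C=C(CC=C)[C@@H](C)CC1 | intermediate
10 | lithium (3S,4S)-3,4-dimethyl-3-(prop-2-en-1-yl)cyclohex-1-en-1-olate | [Li+].[O-]C1=C[C@@](C)(CC=C)[C@@H](C)CC1 | intermediate
11 | (2R,3S,4S)-2,3,4-trimethyl-3-(prop-2-en-1-yl)cyclohexan-1-one | C=CC[C@@]1(C)[C@@H](C)CCC(=O)[C@@H]1C | intermediate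
12 | 2-[(1S,2R,6S)-1,2,6-trimethyl-3-oxocyclohexyl]acetaldehyde | O=CC[C@@]1(C)[C@@H](C)CCC(=O)[C@@H]1C | intermediate
13 | (1R,5S,6S,9R)-1,3-dimethoxy-5,6,9-trimethyl-2-oxabicyclo[3.3.1]nonane (C3 anomers) | CO[C@]12CC[C@H](C)[C@](C)(CC(OC)O1)[C@H]2C | intermediate
14 | orcinol, 5-methylbenzene-1,3-diol | Cc1cc(O)cc(O)c1 | starting material
15 | 1,3-bis(methoxymethoxy)-5-methylbenzene | COCOc1cc(C)cc(OCOC)c1 | intermediate
16 | [2,6-bis(methoxymethoxy)-4-methylphenyl]lithium | [Li]c1c(OCOC)cc(C)cc1OCOC | intermediate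
17 | 2-(but-2-yn-1-yl)-1,3-bis(methoxymethoxy)-5-methylbenzene | CC#CCc1c(OCOC)cc(C)cc1OCOC | intermediate
18 | 2-(but-2-yn-1-yl)-4-chloro-1,3-bis(methoxymethoxy)-5-methylbenzene | CC#CCc1c(OCOC)cc(C)c(Cl)c1OCOC | intermediate
19 | chlorobis(cyclopentadienyl){(2E)-4-[3-chloro-2,6-bis(methoxymethoxy)-4-methylphenyl]but-2-en-2-yl}zirconium | C/C(=C\Cc1c(OCOC)cc(C)c(Cl)c1OCOC)[Zr](Cl)(C1C=CC=C1)C1C=CC=C1 | intermediate
20 | 4-chloro-2-[(2E)-3-iodobut-2-en-1-yl]-1,3-bis(methoxymethoxy)-5-methylbenzene | C/C(I)=C\Cc1c(OCOC)cc(C)c(Cl)c1OCOC | intermediate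
21 | {(2Z)-4-[3-chloro-2,6-bis(methoxymethoxy)-4-methylphenyl]but-2-en-2-yl}lithium | C/C([Li])=C\Cc1c(OCOC)cc(C)c(Cl)c1OCOC | intermediate
22 | lithium {(2Z)-4-[3-chloro-2,6-bis(methoxymethoxy)-4-methylphenyl]but-2-en-2-yl}trimethoxyborate | [Li+].CO[B-](OC)(OC)/C(C)=C/Cc1c(OCOC)cc(C)c(Cl)c1OCOC | intermediate
23 | potassium {(2Z)-4-[3-chloro-2,6-bis(methoxymethoxy)-4-methylphenyl]but-2-en-2-yl}trifluoroborate | [K+].F[B-](F)(F)/C(C)=C/Cc1c(OCOC)cc(C)c(Cl)c1OCOC | intermediate
24 | (1R,3S,5S,6S,9R)-3-{(2E)-4-[3-chloro-2,6-bis(methoxymethoxy)-4-methylphenyl]but-2-en-2-yl}-1-methoxy-5,6,9-trimethyl-2-oxabicyclo[3.3.1]nonane | CO[C@]12CC[C@H](C)[C@](C)(C[C@@H](/C(C)=C/Cc3c(OCOC)cc(C)c(Cl)c3OCOC)O1)[C@H]2C | intermediate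
25 | (2R,3S,4S)-3-[(2S,3E)-5-(3-chloro-2,6-dihydroxy-4-methylphenyl)-2-hydroxy-3-methylpent-3-en-1-yl]-2,3,4-trimethylcyclohexan-1-one | Cc1cc(O)c(C/C=C(\C)[C@@H](O)C[C@@]2(C)[C@@H](C)CCC(=O)[C@@H]2C)c(O)c1Cl | intermediate
26 | 2-chloro-5-hydroxy-6-[(2E,4S)-4-hydroxy-3-methyl-5-[(1S,2R,6S)-1,2,6-trimethyl-3-oxocyclohexyl]pent-2-en-1-yl]-3-methylcyclohexa-2,5-diene-1,4-dione | CC1=C(Cl)C(=O)C(C/C=C(\C)[C@@H](O)C[C@@]2(C)[C@@H](C)CCC(=O)[C@@H]2C)=C(O)C1=O | target

**Step count**

Total: 16 steps. Longest linear sequence: 11 steps (steps 1–8, then 14–16); the arene branch (steps 9–13) is 5 steps.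

**Three steps most likely to fail**

1. Step 14 (oxocarbenium alkenylation). The risks are competing ionisation of the aryl MOM acetals, endocyclic acetal cleavage, protodeboronation and imperfect exo selectivity. Fallback: set out from keto aldehyde 12 (isolated by leaving out the methanol/acid treatment in step 8) and vinyl iodide 20, and join them by a Nozaki–Hiyama–Kishi reaction (CrCl2, NiCl2 (cat.), DMSO/THF, rt). The alkenylchromium species adds only to the aldehyde and gives, after chromatographic removal of the carbinol epimer, (2R,3S,4S)-3-{(2S,3E)-5-[3-chloro-2,6-bis(methoxymethoxy)-4-methylphenyl]-2-hydroxy-3-methylpent-3-en-1-yl}-2,3,4-trimethylcyclohexan-1-one F1. F1 is deprotected under the conditions of step 15 and comes back to the route at 25.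

2. Step 7 (tandem conjugate addition–methylation). The enone is hindered, and the C2 methyl is set kinetically: a rough conformational estimate puts the C2 epimer slightly lower in energy, so slow addition, enolate equilibration or later base or strong acid could erode that centre. Fallback: set out from enone 9, run the conjugate methylation with Me2CuLi in the presence of Me3SiCl, and isolate {[(3S,4S)-3,4-dimethyl-3-(prop-2-en-1-yl)cyclohex-1-en-1-yl]oxy}trimethylsilane F2. Cleaving F2 with MeLi (THF, 0 °C) regenerates lithium enolate 10 free of copper salts; methylation with MeI/DMPU at −78 °C comes back to the route at 11.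

3. Step 6 (anionic oxy-Cope, selenation, elimination). The potassium alkoxide may fragment by retro-allylation, and the selenoxide elimination may be low-yielding. Fallback: set out from enone 5 and add the allyl group by conjugate addition of lithium diallylcuprate in the presence of Me3SiCl (THF, −78 °C) to give trimethyl{[(4S)-4-methyl-3-(prop-2-en-1-yl)cyclohex-1-en-1-yl]oxy}silane F3. Saegusa–Ito oxidation of F3 (Pd(OAc)2, MeCN, rt) comes back to the route at 9.

Further compounds
F1 | step 14 | (2R,3S,4S)-3-{(2S,3E)-5-[3-chloro-2,6-bis(methoxymethoxy)-4-methylphenyl]-2-hydroxy-3-methylpent-3-en-1-yl}-2,3,4-trimethylcyclohexan-1-one | COCOc1cc(C)c(Cl)c(OCOC)c1C/C=C(\C)[C@@H](O)C[C@@]2(C)[C@@H](C)CCC(=O)[C@@H]2C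
F2 | step 7 | {[(3S,4S)-3,4-dimethyl-3-(prop-2-en-1-yl)cyclohex-1-en-1-yl]oxy}trimethylsilane | C[Si](C)(C)OC1=C[C@@](C)(CC=C)[C@@H](C)CC1
F3 | step 6 | trimethyl{[(4S)-4-methyl-3-(prop-2-en-1-yl)cyclohex-1-en-1-yl]oxy}silane | C[Si](C)(C)OC1=CC(CC=C)[C@@H](C)CC1
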